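Ring B of the target is a trans-2,3-dimethylpyranone whose ether oxygen O1 is attached to arene carbon C8a, the carbon ortho to the C4 ketone. Everything rests on disconnecting O1–C8a. An open-chain anti β-hydroxy aryl ketone, which already holds C2 and C3 (from ethyl (S)-3-hydroxybutanoate) and carries fluorine on the future C8a, is closed by intramolecular nucleophilic aromatic substitution. That single operation makes the aryl ether and ring B and leaves both stereocentres as installed. Afterwards only the arene is elaborated: O5 demethylation, a lactone ring across O5/C6 reduced enantioselectively to set the side-chain centre, prenylation at C8 and lactone opening.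

Key step: step 5

Remarks on the chemistry (assumptions)
- Numbering: chromanone numbering (O1, C2, C3, C4, C4a, C5–C8, C8a) is used for compounds 10–16 and 24. The tricyclic lactones 17–22 are numbered as pyrano[2,3-f]chromenes (O1, C2 lactone carbonyl, C3, C4, C4a, C5, C6, C6a, O7, C8, C9, C10, C10a, C10b); tricycle C4, C5, C6, O7, C8, C9, C10 correspond to the side-chain carbon, C7, C8, O1, C2, C3, C4 of the chromanone.
- The secondary hydroxyl is carried unprotected from step 2 onwards, so the ketone-forming step delivers the cyclisation substrate directly.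
- The antipode of the bisphosphine in step 9 is assigned by analogy with 4-substituted coumarins and is to be confirmed on a model 4-propylcoumarin; the mirror-image ligand is used if the sense is opposite.
- Hex-2-ynoic acid and tributyl(3-methylbut-2-en-1-yl)stannane are taken as purchased.

Step 1
Reactants: 1 ethyl (S)-3-hydroxybutanoate
Product: 3 ethyl (2S,3S)-3-hydroxy-2-methylbutanoate, via dilithium alkoxide enolate 2 (not isolated)
Conditions: LiN(i-Pr)2 (2.2 equiv), THF, −78 → −20 °C; MeI (1.3 equiv), DMPU, −78 → 0 °C; aq NH4Cl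
Reagents that add atoms: iodomethane, CI
Why: Fráter–Seebach alkylation: the chelated dilithium alkoxide enolate 2 is methylated on the face away from the C3 methyl group, which should set C2 as S, anti to the hydroxyl, under control of the chiral-pool centre C3.

Step 2
Reactants: 3 ethyl (2S,3S)-3-hydroxy-2-methylbutanoate
Product: 4 (2S,3S)-3-hydroxy-N-methoxy-N,2-dimethylbutanamide
Conditions: MeNH(OMe)·HCl (1.5 equiv), i-PrMgCl (4.1 equiv), THF, −20 → 0 °C; aq NH4Cl
Reagents that add atoms: N,O-dimethylhydroxylamine hydrochloride, CNOC.Cl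
Why: Weinreb amidation of an ester by the chloromagnesium amide made in the flask; the hydroxyl is present as its magnesium alkoxide, which disfavours α-deprotonation, so C2 should not epimerise.

Step 3
Reactants: 5 1-fluoro-3,5-dimethoxybenzene
Product: 6 2-bromo-1-fluoro-3,5-dimethoxybenzene
Conditions: NBS (1.0 equiv), MeCN, 0 °C → rt
Reagents that add atoms: N-bromosuccinimide, O=C1CCC(=O)N1Br
Why: Electrophilic aromatic bromination at C2, para to one methoxy group and ortho to the other, the activated position with the smaller flanking group (F instead of a second OMe); any symmetrical 4-bromo isomer is removed by crystallisation or chromatography.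

Step 4
Reactants: 6 2-bromo-1-fluoro-3,5-dimethoxybenzene; 4 (2S,3S)-3-hydroxy-N-methoxy-N,2-dimethylbutanamide
Product: 10 (2S,3S)-1-(2-fluoro-4,6-dimethoxyphenyl)-3-hydroxy-2-methylbutan-1-one, via aryllithium 7 (not isolated), via chloromagnesium alkoxide 8 (not isolated), via tetrahedral adduct 9 (not isolated)
Conditions: 6 (1.3 equiv) + n-BuLi (1.25 equiv), THF, −78 °C; 4 + i-PrMgCl (1.05 equiv), THF, −40 °C, added at −78 °C, then −50 °C; aq NH4Cl at −78 °C
Reagents that add atoms: none
Why: Bromine–lithium exchange followed by a Weinreb ketone synthesis: the hydroxyl is masked as magnesium alkoxide 8, adduct 9 holds the carbonyl at the ketone oxidation level until the quench, and the sequence stays at or below −50 °C so that the ortho-fluoroaryllithium does not lose LiF to an aryne; no stereocentre takes part.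

Step 5
Reactants: 10 (2S,3S)-1-(2-fluoro-4,6-dimethoxyphenyl)-3-hydroxy-2-methylbutan-1-one
Product: 12 (2S,3S)-5,7-dimethoxy-2,3-dimethylchroman-4-one, via potassium alkoxide 11 (not isolated)
Conditions: KN(SiMe3)2 (1.05 equiv), THF, −78 → 0 °C; pH 7 phosphate buffer
Reagents that add atoms: none
Why: The amide base removes the hydroxyl proton at −78 °C and potassium alkoxide 11 adds to the fluorine-bearing carbon C8a, giving an anionic σ-adduct whose charge is taken up by the ortho C4 carbonyl, after which fluoride leaves (addition–elimination, SNAr). The closest known reaction type is the intramolecular SNAr etherification of ortho-fluoroaryl ketones by tethered alkoxides, which gives chroman-4-ones and related benzo-fused oxygen heterocycles. Ring B closes in a six-membered mode that is formally 6-endo-trig with respect to the C8a=C4a–C4=O acceptor unit (6-exo-trig if counted on the C8a=C8 bond), the same geometry as an oxa-Michael closure to a chromanone. No stereocentre is created: the C2–O bond is never broken, so C2 keeps its chiral-pool S configuration, and C3 keeps the S configuration from step 1, which is also the thermodynamically preferred trans arrangement should any enolisation occur. The selectivity needed is ring closure over retro-aldol cleavage and over enolate-driven loss of water; it is secured by fluoride as leaving group ortho to the ketone, by both methoxy groups lying meta to C8a, by complete alkoxide formation with one equivalent of a non-nucleophilic base at low temperature, and by that base being consumed as KF so that the product does not stand in excess base.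

Step 6
Reactants: 12 (2S,3S)-5,7-dimethoxy-2,3-dimethylchroman-4-one
Product: 14 (2S,3S)-5-hydroxy-7-methoxy-2,3-dimethylchroman-4-one, via dichloroboron chelate 13 (not isolated)
Conditions: BCl3 (1.5 equiv), CH2Cl2, −78 → 0 °C; H2O
Reagents that add atoms: none
Why: Chelation-directed Lewis acid ether cleavage: boron held between the C4 carbonyl oxygen and O5 activates only the peri methyl ether for chloride attack, the C7 methyl ether has no such assistance, and the non-basic conditions leave C2 and C3 alone.

Step 7
Reactants: 14 (2S,3S)-5-hydroxy-7-methoxy-2,3-dimethylchroman-4-one; 15 hex-2-ynoic acid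
Product: 16 (2S,3S)-7-methoxy-2,3-dimethyl-4-oxochroman-5-yl hex-2-ynoate
Conditions: DIC (1.3 equiv), DMAP (10 mol%), CH2Cl2, 0 °C → rt
Reagents that add atoms: none
Why: Steglich-type esterification (carbodiimide activation, DMAP acyl transfer) of the hydrogen-bonded 5-OH under neutral conditions that do not enolise C3; low temperature and a small DMAP charge limit conjugate addition to the ynoate.

Step 8
Reactants: 16 (2S,3S)-7-methoxy-2,3-dimethyl-4-oxochroman-5-yl hex-2-ynoate
Product: 17 (8S,9S)-5-methoxy-8,9-dimethyl-4-propyl-8,9-dihydro-2H,10H-pyrano[2,3-f]chromene-2,10-dione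
Conditions: Ph3PAuCl (5 mol%), AgSbF6 (5 mol%), 1,2-dichloroethane, rt → 50 °C
Reagents that add atoms: none
Why: Gold-catalysed intramolecular hydroarylation of an aryl alkynoate: the cationic gold–alkyne complex is attacked by C6, the only free position ortho to O5 and activated by the ortho C7 methoxy and para O1, in a 6-endo-dig closure, and protodeauration releases the 4-propylcoumarin without a Brønsted acid strong enough to reopen ring B.

Step 9
Reactants: 17 (8S,9S)-5-methoxy-8,9-dimethyl-4-propyl-8,9-dihydro-2H,10H-pyrano[2,3-f]chromene-2,10-dione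
Product: 19 (4R,8S,9S)-5-methoxy-8,9-dimethyl-4-propyl-3,4,8,9-tetrahydro-2H,10H-pyrano[2,3-f]chromene-2,10-dione, via silyl ketene acetal 18 (not isolated)
Conditions: Cu(OAc)2·H2O (5 mol%), (S)-DTBM-SEGPHOS (5.5 mol%), (EtO)2MeSiH (1.3 equiv), toluene, 0 °C → rt; 1 M HCl, THF, 0 °C
Reagents that add atoms: none
Why: CuH-catalysed asymmetric conjugate reduction of a coumarin: the bisphosphine-ligated copper hydride delivers hydride to one face of C4 (catalyst control, 4R), the enolate is trapped as silyl ketene acetal 18 so that the lactone carbonyl is not reduced further, and the limiting silane together with the hindered, strongly donor-substituted C10 ketone should hold back 1,2-reduction.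

Step 10
Reactants: 19 (4R,8S,9S)-5-methoxy-8,9-dimethyl-4-propyl-3,4,8,9-tetrahydro-2H,10H-pyrano[2,3-f]chromene-2,10-dione
Product: 20 (4R,8S,9S)-6-iodo-5-methoxy-8,9-dimethyl-4-propyl-3,4,8,9-tetrahydro-2H,10H-pyrano[2,3-f]chromene-2,10-dione
Conditions: NIS (1.05 equiv), TFA (10 mol%), MeCN, 0 °C → rt
Reagents that add atoms: N-iodosuccinimide, O=C1CCC(=O)N1I
Why: Electrophilic aromatic iodination at the single remaining ring C–H, C6 of the tricycle (C8 of the chromanone), which lies between the methoxy-bearing C5 and the ether-oxygen-bearing C6a; the saturated lactone offers no competing vinylic position.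

Step 11
Reactants: 20 (4R,8S,9S)-6-iodo-5-methoxy-8,9-dimethyl-4-propyl-3,4,8,9-tetrahydro-2H,10H-pyrano[2,3-f]chromene-2,10-dione; 21 tributyl(3-methylbut-2-en-1-yl)stannane
Product: 22 (4R,8S,9S)-5-methoxy-8,9-dimethyl-6-(3-methylbut-2-en-1-yl)-4-propyl-3,4,8,9-tetrahydro-2H,10H-pyrano[2,3-f]chromene-2,10-dione
Conditions: Pd2(dba)3 (5 mol%), AsPh3 (20 mol%), CuI (10 mol%), DMF, 60 °C
Reagents that add atoms: none
Why: Stille coupling of the aryl iodide with the prenylstannane under neutral conditions: oxidative addition, allyl transfer assisted by CuI and reductive elimination at the less substituted allyl terminus should give the linear 3-methylbut-2-enyl group, while lactone, ketone and the C9 centre are not exposed to base.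

Step 12
Reactants: 22 (4R,8S,9S)-5-methoxy-8,9-dimethyl-6-(3-methylbut-2-en-1-yl)-4-propyl-3,4,8,9-tetrahydro-2H,10H-pyrano[2,3-f]chromene-2,10-dione
Product: 24 (3R)-3-[(2S,3S)-5-hydroxy-7-methoxy-2,3-dimethyl-8-(3-methylbut-2-en-1-yl)-4-oxochroman-6-yl]hexanoic acid, via dilithium salt 23 (not isolated)
Conditions: LiOH·H2O (3 equiv), THF/H2O 3:1, 0 °C; 1 M HCl to pH 3–4, 0 °C
Reagents that add atoms: lithium hydroxide, [Li+].[OH-]
Why: Saponification of an aryl lactone at 0 °C: the liberated phenoxide is conjugated with the C4 carbonyl, which lowers the acidity of C3–H during the reaction, and cold acidification gives the acid whose 5-OH is hydrogen-bonded to the ketone and therefore slow to relactonise.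

Compound list
1 | ethyl (S)-3-hydroxybutanoate | CCOC(=O)C[C@H](C)O | starting material
2 | dilithium alkoxide enolate of 1 | CCOC(O[Li])=C[C@H](C)O[Li] | intermediate
3 | ethyl (2S,3S)-3-hydroxy-2-methylbutanoate | O[C@@H](C)[C@H](C)C(=O)OCC | intermediate
4 | (2S,3S)-3-hydroxy-N-methoxy-N,2-dimethylbutanamide | O[C@@H](C)[C@H](C)C(=O)N(C)OC | intermediate
5 | 1-fluoro-3,5-dimethoxybenzene | COc1cc(F)cc(OC)c1 | starting material
6 | 2-bromo-1-fluoro-3,5-dimethoxybenzene | COc1cc(F)c(Br)c(OC)c1 | intermediate
7 | (2-fluoro-4,6-dimethoxyphenyl)lithium | COc1cc(F)c([Li])c(OC)c1 | intermediate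
8 | chloromagnesium alkoxide of 4 | Cl[Mg]O[C@@H](C)[C@H](C)C(=O)N(C)OC | intermediate
9 | tetrahedral adduct of 7 and 8 (lithium hemiaminal alkoxide, chloromagnesium alkoxide) | CON(C)C(O[Li])(c1c(F)cc(OC)cc1OC)[C@@H](C)[C@H](C)O[Mg]Cl | intermediate
10 | (2S,3S)-1-(2-fluoro-4,6-dimethoxyphenyl)-3-hydroxy-2-methylbutan-1-one | O[C@@H](C)[C@H](C)C(=O)c1c(F)cc(OC)cc1OC | intermediate
11 | potassium alkoxide of 10 | [K+].[O-][C@@H](C)[C@H](C)C(=O)c1c(F)cc(OC)cc1OC | intermediate
12 | (2S,3S)-5,7-dimethoxy-2,3-dimethylchroman-4-one | COc1cc(OC)c2c(c1)O[C@@H](C)[C@H](C)C2=O | intermediate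
13 | O5-dichloroboryl chelate of (2S,3S)-5-hydroxy-7-methoxy-2,3-dimethylchroman-4-one | COc1cc(OB(Cl)Cl)c2c(c1)O[C@@H](C)[C@H](C)C2=O | intermediate
14 | (2S,3S)-5-hydroxy-7-methoxy-2,3-dimethylchroman-4-one | COc1cc(O)c2c(c1)O[C@@H](C)[C@H](C)C2=O | intermediate
15 | hex-2-ynoic acid | CCCC#CC(=O)O | starting material
16 | (2S,3S)-7-methoxy-2,3-dimethyl-4-oxochroman-5-yl hex-2-ynoate | CCCC#CC(=O)Oc1cc(OC)cc2O[C@@H](C)[C@H](C)C(=O)c12 | intermediate
17 | (8S,9S)-5-methoxy-8,9-dimethyl-4-propyl-8,9-dihydro-2H,10H-pyrano[2,3-f]chromene-2,10-dione (coumarin fused across O5/C6 of the chromanone) | CCCC1=CC(=O)Oc2c1c(OC)cc3O[C@@H](C)[C@H](C)C(=O)c23 | intermediate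
18 | (4R,8S,9S)-2-[diethoxy(methyl)silyloxy]-5-methoxy-8,9-dimethyl-4-propyl-8,9-dihydro-4H,10H-pyrano[2,3-f]chromen-10-one | CCC[C@@H]1C=C(O[Si](C)(OCC)OCC)Oc2c1c(OC)cc3O[C@@H](C)[C@H](C)C(=O)c23 | intermediate
19 | (4R,8S,9S)-5-methoxy-8,9-dimethyl-4-propyl-3,4,8,9-tetrahydro-2H,10H-pyrano[2,3-f]chromene-2,10-dione | CCC[C@@H]1CC(=O)Oc2c1c(OC)cc3O[C@@H](C)[C@H](C)C(=O)c23 | intermediate
20 | (4R,8S,9S)-6-iodo-5-methoxy-8,9-dimethyl-4-propyl-3,4,8,9-tetrahydro-2H,10H-pyrano[2,3-f]chromene-2,10-dione | CCC[C@@H]1CC(=O)Oc2c1c(OC)c(I)c3O[C@@H](C)[C@H](C)C(=O)c23 | intermediate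
21 | tributyl(3-methylbut-2-en-1-yl)stannane | CCCC[Sn](CCCC)(CCCC)CC=C(C)C | starting material
22 | (4R,8S,9S)-5-methoxy-8,9-dimethyl-6-(3-methylbut-2-en-1-yl)-4-propyl-3,4,8,9-tetrahydro-2H,10H-pyrano[2,3-f]chromene-2,10-dione | CCC[C@@H]1CC(=O)Oc2c1c(OC)c(CC=C(C)C)c3O[C@@H](C)[C@H](C)C(=O)c23 | intermediate
23 | dilithium phenoxide carboxylate of 24 | CCC[C@H](CC(=O)[O-])c1c([O-])c2c(c(CC=C(C)C)c1OC)O[C@@H](C)[C@H](C)C2=O.[Li+].[Li+] | intermediate
24 | (3R)-3-[(2S,3S)-5-hydroxy-7-methoxy-2,3-dimethyl-8-(3-methylbut-2-en-1-yl)-4-oxochroman-6-yl]hexanoic acid | CCC[C@H](CC(=O)O)c1c(O)c2c(c(CC=C(C)C)c1OC)O[C@@H](C)[C@H](C)C2=O | target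

Total step count: 12
Longest linear sequence: 11 steps (steps 1, 2, 4–12; step 3 is the one-step side branch)

Steps most likely to fail

Step 5. Retro-aldol fragmentation of the alkoxide, or base-induced loss of water, may outrun the ring closure; re-aldolisation would also erode the C2 configuration. The fallback sets out from 10 and removes both channels by changing the oxidation level. Dess–Martin periodinane in CH2Cl2 gives the β-diketone 1-(2-fluoro-4,6-dimethoxyphenyl)-2-methylbutane-1,3-dione F1. K2CO3 in DMF then closes the same O1–C8a bond through the enolate oxygen to the chromone 5,7-dimethoxy-2,3-dimethyl-4H-chromen-4-one F2. Asymmetric hydrogenation of the C2=C3 bond (H2, Ru(cod)(2-methylallyl)2, chiral imidazolinylidene ligand from SINpEt·HBF4 and KOt-Bu, antipode chosen for 2S) adds both hydrogens to one face and gives the cis-dimethyl chromanol (2S,3S)-5,7-dimethoxy-2,3-dimethylchroman-4-ol F3, its C4 epimers carried together. Dess–Martin oxidation gives the cis ketone (2S,3R)-5,7-dimethoxy-2,3-dimethylchroman-4-one F4, and DBU in CH2Cl2 epimerises C3 to the trans isomer, rejoining the route at 12.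

Step 9. Hydride delivery to the C10 ketone, or further reduction of the lactone, may compete with conjugate reduction, and facial discrimination at the hindered C4 may be insufficient. The fallback sets out from 17 and takes the ketone out of play before the copper hydride step. Luche reduction (NaBH4, CeCl3·7H2O, MeOH/THF, −20 °C) gives the benzylic alcohol (8S,9R,10R)-10-hydroxy-5-methoxy-8,9-dimethyl-4-propyl-9,10-dihydro-2H,8H-pyrano[2,3-f]chromen-2-one F5 (major C10 epimer; both epimers converge later). The same CuH conditions with excess silane (the hydroxyl is silylated in the flask and freed on acidic work-up) then give (4R,8S,9R,10R)-10-hydroxy-5-methoxy-8,9-dimethyl-4-propyl-3,4,9,10-tetrahydro-2H,8H-pyrano[2,3-f]chromen-2-one F6. Dess–Martin periodinane with NaHCO3 in CH2Cl2 re-oxidises the benzylic alcohol (and any lactol), rejoining the route at 19.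

Step 11. Oxidative addition at the doubly ortho-oxygenated iodide may be slow, and the allyl group may transfer with transposition or the iodide may be lost by protodehalogenation. The fallback sets out from 19 and installs the prenyl group by sigmatropic rearrangement instead of cross-coupling. K2CO3 in MeOH at 0 °C opens the lactone to methyl (3R)-3-[(2S,3S)-5-hydroxy-7-methoxy-2,3-dimethyl-4-oxochroman-6-yl]hexanoate F7. Mitsunobu etherification (3-methylbut-2-en-1-ol, PPh3, DIAD, THF) gives methyl (3R)-3-[(2S,3S)-7-methoxy-2,3-dimethyl-5-(3-methylbut-2-en-1-yloxy)-4-oxochroman-6-yl]hexanoate F8. Eu(fod)3 in toluene at 80–110 °C promotes a para-Claisen sequence (Claisen shift to a blocked ortho carbon, then Cope shift to C8, then tautomerisation) to methyl (3R)-3-[(2S,3S)-5-hydroxy-7-methoxy-2,3-dimethyl-8-(3-methylbut-2-en-1-yl)-4-oxochroman-6-yl]hexanoate F9. LiOH in THF/H2O at 0 °C followed by cold acidification rejoins the route at 24; if F9 relactonises to 22 under the Lewis acid, the same hydrolysis applies.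

Further compounds
F1 | step 5 | 1-(2-fluoro-4,6-dimethoxyphenyl)-2-methylbutane-1,3-dione | CC(=O)C(C)C(=O)c1c(F)cc(OC)cc1OC
F2 | step 5 | 5,7-dimethoxy-2,3-dimethyl-4H-chromen-4-one | COc1cc(OC)c2c(c1)OC(C)=C(C)C2=O
F3 | step 5 | (2S,3S)-5,7-dimethoxy-2,3-dimethylchroman-4-ol, methyl groups cis, C4 epimers carried together | COc1cc(OC)c2c(c1)O[C@@H](C)[C@@H](C)C2O
F4 | step 5 | (2S,3R)-5,7-dimethoxy-2,3-dimethylchroman-4-one | COc1cc(OC)c2c(c1)O[C@@H](C)[C@@H](C)C2=O
F5 | step 9 | (8S,9R,10R)-10-hydroxy-5-methoxy-8,9-dimethyl-4-propyl-9,10-dihydro-2H,8H-pyrano[2,3-f]chromen-2-one | CCCC1=CC(=O)Oc2c1c(OC)cc3O[C@@H](C)[C@H](C)[C@@H](O)c23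
F6 | step 9 | (4R,8S,9R,10R)-10-hydroxy-5-methoxy-8,9-dimethyl-4-propyl-3,4,9,10-tetrahydro-2H,8H-pyrano[2,3-f]chromen-2-one | CCC[C@@H]1CC(=O)Oc2c1c(OC)cc3O[C@@H](C)[C@H](C)[C@@H](O)c23
F7 | step 11 | methyl (3R)-3-[(2S,3S)-5-hydroxy-7-methoxy-2,3-dimethyl-4-oxochroman-6-yl]hexanoate | CCC[C@H](CC(=O)OC)c1c(O)c2c(cc1OC)O[C@@H](C)[C@H](C)C2=O
F8 | step 11 | methyl (3R)-3-[(2S,3S)-7-methoxy-2,3-dimethyl-5-(3-methylbut-2-en-1-yloxy)-4-oxochroman-6-yl]hexanoate | CCC[C@H](CC(=O)OC)c1c(OCC=C(C)C)c2c(cc1OC)O[C@@H](C)[C@H](C)C2=O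
F9 | step 11 | methyl (3R)-3-[(2S,3S)-5-hydroxy-7-methoxy-2,3-dimethyl-8-(3-methylbut-2-en-1-yl)-4-oxochroman-6-yl]hexanoate | CCC[C@H](CC(=O)OC)c1c(O)c2c(c(CC=C(C)C)c1OC)O[C@@H](C)[C@H](C)C2=O
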